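It is easy to take the reagent for the limiting reagent and cap the product at its saturation level of 110 mM, because that level is lower than every charge of starting material.

| flask | starting material | gas | time |
|---|---|---|---|
| east | 0.20 M | 110 mM (held) | 6.0 h |
| south-west | 0.40 M | 110 mM (held) | 6.0 h |
| south-east | 0.80 M | 110 mM (held) | 6.0 h |

    2 starting material → homo dimer (k1 = 0.0039 L mol⁻¹ min⁻¹)
    starting material ⇌ intermediate + leaving ligand (K2 = 0.018 M, k2 = 0.033 min⁻¹)
    reagent + intermediate → product (k3 = 74 L mol⁻¹ min⁻¹)
    gas ⇌ reagent, rate k4*(csat - [reagent]) (k4 = 1.1 min⁻¹, csat = 110 mM)

- percent here means starting material units held: one homo dimer counts as two
- a doubled species enters its step squared and goes two at a time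
- at the start none of reagent is dissolved
- "hardly changes" means that all values lie within two and a half points (for a concentration: within two and a half percent of the largest)
- run time (east): 6.0 h

1. [product] at the end for east, south-west, south-east, in this order
2. the shape of the row from first to last (hardly changes / falls, then rises / rises all the way / falls all the way / rises, then falls)

So I write the balance of the reagent. The held gas feeds it at up to 0.121 M min⁻¹, while dissociation in the flask south-east demands at most 0.0264 M min⁻¹. The supply is 4.58 times that demand, so the reagent is a flow and not a stock, and what counts is where the starting material goes. It can dissociate, first order, towards product, or dimerise, second order. I fold the two into one number, here for the flask east: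

D = 2 × 0.0039 L mol⁻¹ min⁻¹ × 0.20 M / 0.033 min⁻¹ = 0.0473

This D, the loss number, is the rate of loss to homo dimer over the rate of dissociation at the start. As the starting material falls to a fraction x of its charge, the share going to product becomes 1/(1 + Dx). Averaged over the whole run, this gives:

share to product = ln(1 + D)/D

east: D = 0.0473, product 0.195 M

south-west: D = 0.0945, product 0.382 M

south-east: D = 0.189, product 0.733 M

Is one number enough? The half-life of the starting material by the forward step of dissociation, taken by itself, is 0.350 h, and the run lasts 17.1 of these, so time is not short. Return of the intermediate, reckoned against the full charge of leaving ligand south-east, stands to capture at saturation as 0.180, so I keep D, but because that ratio is not zero I expect slightly more homo dimer south-east than it says.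

The forecast gives 0.195 M, 0.381 M and 0.728 M, the last lower than mine, and says the row rises all the way, with the loss set by the “dimer side-reaction, which grows with concentration”.

The simulation gives 0.195 M, 0.382 M and 0.729 M, so the row rises all the way. In the flask east the homo dimer holds 2.33% of the charge at 6.00 h, and the loss number of that flask gives 2.29%. In the flask south-east, D = 0.189 gives 8.41% for the homo dimer, and the flask holds 8.88% at 6.00 h.

All constants belong to no real substance; the flask was simulated.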